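## Retrosynthetic overview

1. Target 26 comes from allyl ester 25 (Pd(0) deallylation); its 2Z acid alkene comes from an Ando HWE of aldehyde 17 with phosphonate 23.
2. Aldehyde 17 comes from methyl alkyne 13 and acrolein: syn-hydrozirconation, then Cu-catalysed 1,4-addition, fixes the 6E trisubstituted alkene.
3. Enoate 13 comes from alkylidene phosphonoacetate 6 and 3-(furan-3-yl)propanal 11 by a new reductive Still–Gennari olefination (Z methyl enoate); 6 comes from ynal 4 by Knoevenagel condensation.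
4. Key step: ynal 4 comes from (S)-carvone 1 by C–O bond formation at C3 (nucleophilic epoxidation) and C=N bond formation at C1 (tosylhydrazone). These trigger the Eschenmoser–Tanabe cleavage of C2–C3; the epoxide oxygen ends up as the aldehyde oxygen and C5 of carvone becomes C9 of 26.
5. Rings: none is built. The furan is bought as 3-bromofuran; the only ring made is the transient oxirane of step 1, which is opened together with the carvone ring in step 2.

Assumption: stereo-mixtures that are erased later (alkene geometry of 6, C-2 of 23) are carried on unseparated, and epoxide 2 is drawn as its major trans isomer.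

## Route

Step 1
Reactants: 1 (S)-(+)-carvone
Product: 2 (1S,4S,6S)-1-methyl-4-(prop-1-en-2-yl)-7-oxabicyclo[4.1.0]heptan-2-one
Conditions: 30% H2O2, NaOH (cat.), MeOH, 0 °C
Reagents that add atoms: hydrogen peroxide, OO
Why: Weitz–Scheffer nucleophilic epoxidation forms the C3–O bond only at the enone (the isopropenyl group is no acceptor), anti to the C5 substituent; both new stereocentres are erased in step 2.

Step 2
Reactants: 2 (1S,4S,6S)-1-methyl-4-(prop-1-en-2-yl)-7-oxabicyclo[4.1.0]heptan-2-one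
Product: 4 (3R)-3-(prop-1-en-2-yl)hept-5-ynal, via epoxyketone tosylhydrazone 3 (not isolated)
Conditions: TsNHNH2 (1.0 equiv), AcOH/CH2Cl2 1:1, −20 °C → rt
Reagents that add atoms: none
Why: Eschenmoser–Tanabe fragmentation: the hydrazone C=N lets the epoxide open and N2 and sulfinate leave, cleaving C2–C3 into the 2-butynyl arm and the aldehyde arm, while the stereocentre is untouched (its label changes from S to R only through the priority rules).

Step 3
Reactants: 4 (3R)-3-(prop-1-en-2-yl)hept-5-ynal; 5 methyl 2-[bis(2,2,2-trifluoroethoxy)phosphoryl]acetate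
Product: 6 methyl (5S)-2-[bis(2,2,2-trifluoroethoxy)phosphoryl]-5-(prop-1-en-2-yl)non-2-en-7-ynoate (E/Z mixture)
Conditions: TiCl4, N-methylmorpholine, THF, 0 °C → rt
Reagents that add atoms: none
Why: Lehnert-type TiCl4/amine Knoevenagel condensation of the unhindered aldehyde with the acidic phosphonoacetate; the alkene geometry does not matter because this double bond is reduced in step 6.

Step 4
Reactants: 7 3-bromofuran; 8 oxetane
Product: 10 3-(furan-3-yl)propan-1-ol, via 3-furyllithium 9 (not isolated)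
Conditions: n-BuLi, THF, −78 °C; then oxetane, BF3·OEt2, −78 °C
Reagents that add atoms: none
Why: Br–Li exchange gives 3-furyllithium, which keeps its position at −78 °C and opens BF3-activated oxetane by SN2 to the three-carbon alcohol.

Step 5
Reactants: 10 3-(furan-3-yl)propan-1-ol
Product: 11 3-(furan-3-yl)propanal
Conditions: PhI(OAc)2, TEMPO (10 mol %), CH2Cl2, rt
Reagents that add atoms: none
Why: TEMPO/PhI(OAc)2 oxidation of the primary alcohol stops at the aldehyde and leaves the furan alone.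

Step 6
Reactants: 6 methyl (5S)-2-[bis(2,2,2-trifluoroethoxy)phosphoryl]-5-(prop-1-en-2-yl)non-2-en-7-ynoate; 11 3-(furan-3-yl)propanal
Product: 13 methyl (2Z)-5-(furan-3-yl)-2-[(3S)-3-(prop-1-en-2-yl)hept-5-yn-1-yl]pent-2-enoate, via potassium phosphonoenolate 12 (not isolated)
Conditions: K-Selectride (1.0 equiv), THF, −78 °C; 18-crown-6 (5 equiv); then 11, −78 → −20 °C
Reagents that add atoms: none
Why: Proposed new method: K-Selectride adds hydride 1,4 to the doubly activated alkene of 6 and so makes, regiospecifically, the same potassium phosphonoenolate that KHMDS/18-crown-6 gives in a Still–Gennari olefination, whose kinetic adduct with aldehyde 11 eliminates fast and irreversibly (electron-poor trifluoroethyl phosphonate) to the Z trisubstituted enoate with the ester cis to the furylethyl chain; the closest known reaction types are the Michael-initiated Horner–Wadsworth–Emmons olefination of vinylphosphonates and the K-Selectride conjugate reduction–enolate trapping, which have not been combined in the Z-selective bis(trifluoroethyl)phosphonate series.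

Step 7
Reactants: 13 methyl (2Z)-5-(furan-3-yl)-2-[(3S)-3-(prop-1-en-2-yl)hept-5-yn-1-yl]pent-2-enoate; 14 acrolein
Product: 17 methyl (2Z)-5-(furan-3-yl)-2-[(3S,5E)-6-methyl-9-oxo-3-(prop-1-en-2-yl)non-5-en-1-yl]pent-2-enoate, via alkenylzirconocene chloride 15 (not isolated), via silyl enol ether 16 (not isolated)
Conditions: Cp2Zr(H)Cl (1.5 equiv), THF, rt → 40 °C; then CuI·0.75DMS (10 mol %), acrolein (3 equiv), TMSCl, −40 → 0 °C; 1 M HCl work-up
Reagents that add atoms: none
Why: Syn-hydrozirconation of the alkyne (much faster than of the hindered isopropenyl group) puts Zr on the less hindered methyl-bearing carbon and so fixes the E geometry, and Zr-to-Cu transmetalation with TMSCl-assisted conjugate addition to acrolein transfers the alkenyl group with retention.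

Step 8
Reactants: 18 diphenyl phosphite; 19 prop-2-en-1-yl bromoacetate
Product: 20 prop-2-en-1-yl 2-(diphenoxyphosphoryl)acetate
Conditions: Et3N, CH2Cl2, 0 °C → rt
Reagents that add atoms: none
Why: Michaelis–Becker-type P-alkylation of the acidic diaryl phosphite (Ando's reagent synthesis).

Step 9
Reactants: 20 prop-2-en-1-yl 2-(diphenoxyphosphoryl)acetate; 21 5-bromo-2-methylpent-2-ene
Product: 23 prop-2-en-1-yl 2-(diphenoxyphosphoryl)-6-methylhept-5-enoate (racemic), via sodium phosphonoenolate 22 (not isolated)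
Conditions: NaH, DMSO, rt; then 21, NaI (cat.), 50 °C
Reagents that add atoms: none
Why: SN2 C-alkylation of the stabilised phosphonoacetate anion by the primary homoallylic bromide; the new stereocentre is lost in step 10.

Step 10
Reactants: 17 methyl (2Z)-5-(furan-3-yl)-2-[(3S,5E)-6-methyl-9-oxo-3-(prop-1-en-2-yl)non-5-en-1-yl]pent-2-enoate; 23 prop-2-en-1-yl 2-(diphenoxyphosphoryl)-6-methylhept-5-enoate
Product: 25 prop-2-en-1-yl (2Z,6E,9S)-9-[(3Z)-6-(furan-3-yl)-3-(methoxycarbonyl)hex-3-en-1-yl]-6,10-dimethyl-2-(4-methylpent-3-en-1-yl)undeca-2,6,10-trienoate, via homoprenyl phosphonoenolate 24 (not isolated)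
Conditions: t-BuOK, THF, −78 °C; then 17, −78 → 0 °C
Reagents that add atoms: none
Why: Ando Z-selective Horner–Wadsworth–Emmons olefination: the diaryl phosphonate makes elimination from the kinetic adduct fast, giving the 2Z enoate with the ester cis to the chain.

Step 11
Reactants: 25 prop-2-en-1-yl (2Z,6E,9S)-9-[(3Z)-6-(furan-3-yl)-3-(methoxycarbonyl)hex-3-en-1-yl]-6,10-dimethyl-2-(4-methylpent-3-en-1-yl)undeca-2,6,10-trienoate
Product: 26 (2Z,6E,9S)-9-[(3Z)-6-(furan-3-yl)-3-(methoxycarbonyl)hex-3-en-1-yl]-6,10-dimethyl-2-(4-methylpent-3-en-1-yl)undeca-2,6,10-trienoic acid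
Conditions: Pd(PPh3)4 (5 mol %), morpholine, THF, rt
Reagents that add atoms: none
Why: Tsuji–Trost deallylation transfers the allyl group to morpholine under neutral conditions and frees the acid without touching the methyl ester, the furan or any alkene.

## Compound list

1 | (S)-(+)-carvone | C=C(C)[C@@H]1CC(=O)C(C)=CC1 | starting material
2 | (1S,4S,6S)-1-methyl-4-(prop-1-en-2-yl)-7-oxabicyclo[4.1.0]heptan-2-one | C=C(C)[C@@H]1CC(=O)[C@@]2(C)O[C@H]2C1 | intermediate
3 | N-tosylhydrazone of 2 (C=N in place of C=O, ring stereocentres as in 2) | C=C(C)[C@@H]1CC(=NNS(=O)(=O)c3ccc(C)cc3)[C@@]2(C)O[C@H]2C1 | intermediate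
4 | (3R)-3-(prop-1-en-2-yl)hept-5-ynal | C=C(C)[C@H](CC#CC)CC=O | intermediate
5 | methyl 2-[bis(2,2,2-trifluoroethoxy)phosphoryl]acetate | COC(=O)CP(=O)(OCC(F)(F)F)OCC(F)(F)F | starting material
6 | methyl (5S)-2-[bis(2,2,2-trifluoroethoxy)phosphoryl]-5-(prop-1-en-2-yl)non-2-en-7-ynoate (E/Z mixture) | C=C(C)[C@H](CC#CC)CC=C(C(=O)OC)P(=O)(OCC(F)(F)F)OCC(F)(F)F | intermediate
7 | 3-bromofuran | Brc1ccoc1 | starting material
8 | oxetane | C1COC1 | starting material
9 | 3-furyllithium | [Li]c1ccoc1 | intermediate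
10 | 3-(furan-3-yl)propan-1-ol | OCCCc1ccoc1 | intermediate
11 | 3-(furan-3-yl)propanal | O=CCCc1ccoc1 | intermediate
12 | potassium enolate of methyl (5S)-2-[bis(2,2,2-trifluoroethoxy)phosphoryl]-5-(prop-1-en-2-yl)non-7-ynoate | C=C(C)[C@H](CC#CC)CCC(=C([O-])OC)P(=O)(OCC(F)(F)F)OCC(F)(F)F.[K+] | intermediate
13 | methyl (2Z)-5-(furan-3-yl)-2-[(3S)-3-(prop-1-en-2-yl)hept-5-yn-1-yl]pent-2-enoate | C=C(C)[C@H](CC#CC)CC/C(=C/CCc1ccoc1)C(=O)OC | intermediate
14 | acrolein | C=CC=O | starting material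
15 | (E)-alkenylzirconocene chloride from 13 (Cp2ZrCl on the methyl-bearing alkene carbon, H syn on the neighbouring carbon) | C=C(C)[C@H](C/C=C(\C)[Zr](Cl)(C1C=CC=C1)C1C=CC=C1)CC/C(=C/CCc1ccoc1)C(=O)OC | intermediate
16 | trimethylsilyl enol ether of 17 | C=C(C)[C@H](C/C=C(\C)CC=CO[Si](C)(C)C)CC/C(=C/CCc1ccoc1)C(=O)OC | intermediate
17 | methyl (2Z)-5-(furan-3-yl)-2-[(3S,5E)-6-methyl-9-oxo-3-(prop-1-en-2-yl)non-5-en-1-yl]pent-2-enoate | C=C(C)[C@H](C/C=C(\C)CCC=O)CC/C(=C/CCc1ccoc1)C(=O)OC | intermediate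
18 | diphenyl phosphite | O=[PH](Oc1ccccc1)Oc1ccccc1 | starting material
19 | prop-2-en-1-yl bromoacetate (allyl bromoacetate) | C=CCOC(=O)CBr | starting material
20 | prop-2-en-1-yl 2-(diphenoxyphosphoryl)acetate | C=CCOC(=O)CP(=O)(Oc1ccccc1)Oc1ccccc1 | intermediate
21 | 5-bromo-2-methylpent-2-ene | CC(C)=CCCBr | starting material
22 | sodium enolate of 20 | C=CCOC([O-])=CP(=O)(Oc1ccccc1)Oc1ccccc1.[Na+] | intermediate
23 | prop-2-en-1-yl 2-(diphenoxyphosphoryl)-6-methylhept-5-enoate (racemic) | C=CCOC(=O)C(CCC=C(C)C)P(=O)(Oc1ccccc1)Oc1ccccc1 | intermediate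
24 | potassium enolate of 23 | C=CCOC([O-])=C(CCC=C(C)C)P(=O)(Oc1ccccc1)Oc1ccccc1.[K+] | intermediate
25 | prop-2-en-1-yl (2Z,6E,9S)-9-[(3Z)-6-(furan-3-yl)-3-(methoxycarbonyl)hex-3-en-1-yl]-6,10-dimethyl-2-(4-methylpent-3-en-1-yl)undeca-2,6,10-trienoate | C=C(C)[C@H](C/C=C(\C)CC/C=C(/CCC=C(C)C)C(=O)OCC=C)CC/C(=C/CCc1ccoc1)C(=O)OC | intermediate
26 | (2Z,6E,9S)-9-[(3Z)-6-(furan-3-yl)-3-(methoxycarbonyl)hex-3-en-1-yl]-6,10-dimethyl-2-(4-methylpent-3-en-1-yl)undeca-2,6,10-trienoic acid | C=C(C)[C@H](C/C=C(\C)CC/C=C(/CCC=C(C)C)C(=O)O)CC/C(=C/CCc1ccoc1)C(=O)OC | target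

## Step count and risks

Total step count: 11. Longest linear sequence: 7 steps (1 → 2 → 3 → 6 → 7 → 10 → 11, from carvone).

The three steps most likely to fail:

(i) The new reductive olefination (step 6). The tri-sec-butylborane left by the hydride may hold on to enolate 12 or to the aldolate and lower conversion or the Z/E ratio, and 6 may partly deconjugate before reduction. The fallback uses only known chemistry and sets out from ynal 4. NaBH4 (MeOH, 0 °C) gives (3R)-3-(prop-1-en-2-yl)hept-5-yn-1-ol F1. I2, PPh3 and imidazole give (5R)-7-iodo-5-(prop-1-en-2-yl)hept-2-yne F2. Alkylation of the sodium salt of 5 (NaH, DMSO) with F2 gives methyl (5S)-2-[bis(2,2,2-trifluoroethoxy)phosphoryl]-5-(prop-1-en-2-yl)non-7-ynoate F3. A classical Still–Gennari olefination of F3 with 11 (KHMDS, 18-crown-6, THF, −78 °C) comes back to the route at 13, replacing steps 3 and 6.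

(ii) The hydrozirconation/conjugate addition (step 7). The Zr-to-Cu transfer of the hindered α-methyl alkenyl group and the 1,4-addition to acrolein may be slow, and hydrozirconation may give some regioisomer or touch the ester. The fallback sets out from 13. Hydrozirconation followed by iodine gives methyl (2Z)-5-(furan-3-yl)-2-[(3S,5E)-6-iodo-3-(prop-1-en-2-yl)hept-5-en-1-yl]pent-2-enoate F4, which can be freed from regioisomer by chromatography. Negishi coupling with commercial (1,3-dioxolan-2-ylethyl)zinc bromide (Pd(dppf)Cl2, THF) gives methyl (2Z)-2-[(3S,5E)-8-(1,3-dioxolan-2-yl)-6-methyl-3-(prop-1-en-2-yl)oct-5-en-1-yl]-5-(furan-3-yl)pent-2-enoate F5. Mild acetal hydrolysis (PPTS, acetone/water) comes back to the route at 17.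

(iii) The Ando olefination (step 10). With the large α-homoprenyl group the diphenyl phosphonate may give an inadequate Z/E ratio, and the isomers may be hard to separate. The fallback sets the geometry by a sigmatropic step and sets out from 17. A Morita–Baylis–Hillman reaction with allyl acrylate (DABCO) gives prop-2-en-1-yl (6E,9S)-9-[(3Z)-6-(furan-3-yl)-3-(methoxycarbonyl)hex-3-en-1-yl]-3-hydroxy-6,10-dimethyl-2-methylideneundeca-6,10-dienoate F6. Ethyl vinyl ether with Hg(OAc)2 gives the 3-(ethenyloxy) derivative of F6, prop-2-en-1-yl (6E,9S)-3-(ethenyloxy)-9-[(3Z)-6-(furan-3-yl)-3-(methoxycarbonyl)hex-3-en-1-yl]-6,10-dimethyl-2-methylideneundeca-6,10-dienoate F7. Heating F7 (toluene, 110 °C) brings about a Claisen rearrangement through a chair with the chain equatorial, which places the chain cis to the ester and gives prop-2-en-1-yl (2Z,6E,9S)-9-[(3Z)-6-(furan-3-yl)-3-(methoxycarbonyl)hex-3-en-1-yl]-6,10-dimethyl-2-(3-oxopropyl)undeca-2,6,10-trienoate F8. A Wittig reaction of F8 with isopropylidenetriphenylphosphorane comes back to the route at 25.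

## Further compounds

F1 | step 6 | (3R)-3-(prop-1-en-2-yl)hept-5-yn-1-ol | C=C(C)[C@H](CC#CC)CCO
F2 | step 6 | (5R)-7-iodo-5-(prop-1-en-2-yl)hept-2-yne | C=C(C)[C@H](CC#CC)CCI
F3 | step 6 | methyl (5S)-2-[bis(2,2,2-trifluoroethoxy)phosphoryl]-5-(prop-1-en-2-yl)non-7-ynoate | C=C(C)[C@H](CC#CC)CCC(C(=O)OC)P(=O)(OCC(F)(F)F)OCC(F)(F)F
F4 | step 7 | methyl (2Z)-5-(furan-3-yl)-2-[(3S,5E)-6-iodo-3-(prop-1-en-2-yl)hept-5-en-1-yl]pent-2-enoate | C=C(C)[C@H](C/C=C(\C)I)CC/C(=C/CCc1ccoc1)C(=O)OC
F5 | step 7 | methyl (2Z)-2-[(3S,5E)-8-(1,3-dioxolan-2-yl)-6-methyl-3-(prop-1-en-2-yl)oct-5-en-1-yl]-5-(furan-3-yl)pent-2-enoate | C=C(C)[C@H](C/C=C(\C)CCC1OCCO1)CC/C(=C/CCc1ccoc1)C(=O)OC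
F6 | step 10 | prop-2-en-1-yl (6E,9S)-9-[(3Z)-6-(furan-3-yl)-3-(methoxycarbonyl)hex-3-en-1-yl]-3-hydroxy-6,10-dimethyl-2-methylideneundeca-6,10-dienoate | C=C(C)[C@H](C/C=C(\C)CCC(O)C(=C)C(=O)OCC=C)CC/C(=C/CCc1ccoc1)C(=O)OC
F7 | step 10 | prop-2-en-1-yl (6E,9S)-3-(ethenyloxy)-9-[(3Z)-6-(furan-3-yl)-3-(methoxycarbonyl)hex-3-en-1-yl]-6,10-dimethyl-2-methylideneundeca-6,10-dienoate | C=C(C)[C@H](C/C=C(\C)CCC(OC=C)C(=C)C(=O)OCC=C)CC/C(=C/CCc1ccoc1)C(=O)OC
F8 | step 10 | prop-2-en-1-yl (2Z,6E,9S)-9-[(3Z)-6-(furan-3-yl)-3-(methoxycarbonyl)hex-3-en-1-yl]-6,10-dimethyl-2-(3-oxopropyl)undeca-2,6,10-trienoate | C=C(C)[C@H](C/C=C(\C)CC/C=C(/CCC=O)C(=O)OCC=C)CC/C(=C/CCc1ccoc1)C(=O)OC
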